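## Structural features

The target is a 2,3-trans flavan-3-ol. A chroman (arene ring A fused to the oxygen heterocycle ring C) carries a 4-hydroxy-3,5-dimethoxyphenyl group (ring B) on C2, a hydroxyl on C3 and a plain methylene at C4. Ring A is a resorcinol-type arene with O1 on C8a, a methoxy group on C7, hydrogens on C6 and C8, and on C5 a two-carbon chain ending in a 3-hydroxyphenyl ring (ring D). The only stereocentres are the neighbours C2 (R) and C3 (S), trans to each other. The fragile points are the C2–O1 bond (a benzylic ether next to an oxygenated arene, open to acid ionisation and to hydrogenolysis), the two free phenols, and the electron-rich ring A, which is nucleophilic at C6 and C8 and activates C4 towards oxidants. The real difficulty is the 1,2,3,5-pattern of ring A: C4a must carry C4, C5 the phenethyl chain, C7 the only methyl ether and C8a the ring oxygen, and arene substitution chemistry does not deliver this selectively. The key step uses the fact that the C8a–C4a edge has the pattern of a carboxyl carbon and its α-carbon. In a δ-lactone O1–C8a(=O)–C4a–C4–C3–C2 that already holds both stereocentres, C4a is nucleophilic and C8a electrophilic, and C5–C8 map onto a methyl enone (C5 the β-carbon with the chain, C7 the carbonyl, C8 the methyl).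

## Logic of the disconnections

24 to 23. The three O–CH2Ph bonds (on O3, on the ring B phenol and on the ring D phenol) are cut. Every hydroxyl of 24 would interfere with enolate, Lewis acid and alkylation steps, and one neutral reduction can free all three. The gain is that no hydroxyl needs to be differentiated at the end. The forward step must remove three benzyl groups and leave the cyclic benzylic C2–O1 bond alone.

23 to 22. The O–CH3 bond on C7 is cut. The C7 oxygen is the former ketone oxygen and is the only free hydroxyl of 22, so the question of which ring A oxygen is methylated does not arise. The demand is that O3 and both other phenols are capped beforehand.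

22 to 19. Ring A is taken out of the aromatic state: two hydrogens return to C5 and C6, and the C7 hydroxyl becomes a ketone conjugated with the O1–C8a=C8 enol ether. In 19 all six ring A carbons come from carbonyl condensations, so the substitution pattern is fixed by which carbon is bonded to which. The forward step must dehydrogenate the carbocycle only and spare C2 and C4. It erases C4a and C5, so their configuration in 19 is irrelevant.

19 to 10 and 15 (key disconnection). The C4a–C5 and C8–C8a bonds are cut. The O1–C8a bond is kept on paper but is broken and re-formed in the flask. This gives two fragments of similar size: 10 holds both stereocentres, ring C and the C8a–C4a edge, and 15 holds C5–C8 with the chain. Connectivity and configuration of 10 and 19 need no correction: (5S,6R) in 10 is the same spatial arrangement as (3S,2R) in the chroman. The forward step needs 1,4-addition to 15, Claisen closure from the methyl side, and an O3 protecting group that neither leaves nor migrates when the C2 alkoxide is set free. A silyl ether would be the obvious choice at O3, but it can hop to the neighbouring alkoxide and then allow a five-membered closure from O3, so a benzyl ether is used. It also saves a deprotection step.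

15 to 13 and 14, then 13 to 12 to 11. The C=C bond of the enone is cut by a carbonyl olefination, which sets the E geometry under thermodynamic control. 13 goes back by ester reduction and double O-benzylation to 11. The ring D phenol is capped once, in the first step of this branch.

10 to 9 to 7 (through 8). The O3–benzyl bond is cut first. Then the lactone C6–O1 bond (the later C2–O1 bond) is cut, which leads back to a trans epoxide with a pendant carboxyl group. Anti opening of a trans epoxide at the benzylic carbon gives the trans relationship of aryl and oxygen on the ring. The forward step must open the epoxide in the 6-endo mode with inversion, and the free hydroxy lactone must be capped before the acyl group can move to the five-membered lactone.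

7 to 6. The epoxide oxygen is removed to give an E-alkene. Both C–O stereocentres then depend on one catalyst-controlled face selection, which must give the (S,S) epoxide.

6 to 3 and 4, then 3 to 2 to 1. The C2–C3 bond of the pentenoate is cut by a [3,3] shift of a ketene acetal derived from 3 and 4, which delivers the E-alkene and the two-carbon ester arm together. 3 comes from vinyl addition to 2, and 2 from O-benzylation of 1. The stereocentre of 3 is lost in the rearrangement, so no control is needed there.

## Other disconnections considered

Alternative 1: The cut goes through C3–C4 and O1–C2. Ring C would be assembled from the salicyl alcohol A2 (ring A with its hydroxymethyl group as C4) and the E-styrylboronate A3 (ring B with C2 and C3).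
- Forward key step: a chiral BINOL-derived phosphoric acid would dehydrate A2 to the o-quinone methide and steer its [4+2] cycloaddition with A3 to the trans-3-borylchroman A1. Oxidation of the C–B bond with retention and one hydrogenolysis would finish.
- In favour: ring C and both stereocentres come from one convergent catalytic step. The E geometry of A3 is transcribed into the trans relationship. The end game is two steps and O3 needs no protecting group.
- Against: the quinone methide from A2 has an unsubstituted methylene terminus, so both new stereocentres lie on the dienophile carbons. The catalyst must tell the faces of A3 apart while holding a short-lived partner that tends to dimerise. A1 has a free hydroxyl para to C2, so under the acid the C2–O1 bond can reopen to a para-quinone methide and erode diastereomer ratio and ee. A2 is itself a 1,2,3,5-tetrasubstituted arene whose hydroxymethyl group must sit between the phenol and the chain, so the ring A problem is only moved to an ortho-functionalisation that would prefer the less hindered positions.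
- Comparison: on structure it builds ring C late on an aromatic ring A, and the chosen plan builds ring A late on ring C. On mechanism it is a stereospecific cycloaddition against a stepwise annulation with no stereochemical content. On convergence and step count the alternative is the better. On precedent the two are equal, since neither key step has a direct precedent for this substitution pattern. The chosen plan is the better on certainty of absolute configuration and on ring A regiochemistry.

Alternative 2: The cut is C4–C4a. Ring C would close by attack of ring A on a terminal epoxide in the aryl ether A5, which already carries C2 and C3.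
- Forward key step: BF3·OEt2 or hexafluoroisopropanol would activate the epoxide of A5, and C4a would attack the CH2 carbon to give the flavan-3-ol A4. Removal of the tosylate and one hydrogenolysis would follow.
- In favour: the reaction type is known for aryl glycidyl ethers and the six-membered mode is usual there. The C3 hydroxyl is set free directly with no protecting group. Ring A enters as a simple 1,3,5-trisubstituted phenol ether.
- Against: ring A offers two different ortho carbons to the tether. C4a is para to the methoxy group but next to the chain, and C8 lies between the two oxygens. Closure through C8 would exchange chain and methoxy group on ring A, and nothing in A5 enforces the choice. The C2–O1 bond of A5 is a secondary benzylic aryl ether that the same Lewis acid can ionise (the reason for the tosylate on ring B), and making it with defined configuration is a further task.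
- Comparison: on structure both plans keep the stereocentres out of the key bond formation. On mechanism it is an electrophilic aromatic substitution whose regiochemistry rests on arene electronics, against an annulation whose regiochemistry rests on connectivity. On precedent and on the free C3 hydroxyl the alternative is the better. On step count it is about equal. The chosen plan is the better on regiochemical certainty.

Alternative 3: The cut is C8a–O1. Ring C would close by C–O coupling of the anti diol monoether A7, which carries bromine on C8a.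
- Forward key step: Pd(OAc)2 (divalent palladium, reduced in the flask to zerovalent palladium), a bulky di-tert-butylbiarylphosphine and Cs2CO3 would join the C2 hydroxyl to C8a and give the protected flavan A6. Acetal cleavage and hydrogenolysis would follow.
- In favour: intramolecular palladium etherification of aryl bromides with secondary alcohols is well precedented. The C2–O bond of the alcohol is never broken, so stereochemical fidelity is the best of all four plans. The conditions are only weakly basic.
- Against: A7 needs a ring A with bromine, the C4 methylene and the chain on three neighbouring carbons in fixed order, which is again the 1,2,3,5-pattern problem, now solved by several steps of arene chemistry. The palladium alkoxide of a secondary benzylic alcohol can undergo β-hydride elimination to the ketone. The final acetal cleavage exposes the C2–O1 bond to acid.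
- Comparison: on structure it closes ring C last on a finished ring A. On mechanism it is reductive elimination against carbonyl condensation. On precedent and on stereochemical safety of the ring closure the alternative is the better. On step count it is probably equal or longer once A7 is made. The chosen plan is the better on ring A regiochemistry.

Key step: step 10

Remark: the L-fructose-derived epoxidation ketone (enantiomer of the usual D-fructose-derived Shi ketone, accessible from L-sorbose) is taken to be available as a catalyst.

Remark: 17 to 21 are carried as mixtures at C4a and C5, which become sp2 in step 11.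

## Route

Step 1
Reactants: 1 syringaldehyde
Product: 2 4-(benzyloxy)-3,5-dimethoxybenzaldehyde
Conditions: BnBr, K2CO3, DMF, 60 °C
Reagents that add atoms: benzyl bromide, BrCc1ccccc1
Why: Williamson etherification of the acidic 2,6-dimethoxyphenol; the aldehyde is not enolisable and is untouched.

Step 2
Reactants: 2 4-(benzyloxy)-3,5-dimethoxybenzaldehyde
Product: 3 rac-1-[4-(benzyloxy)-3,5-dimethoxyphenyl]prop-2-en-1-ol
Conditions: CH2=CHMgBr, THF, 0 °C; then H2O (aq NH4Cl work-up)
Reagents that add atoms: vinylmagnesium bromide, C=C[Mg]Br
Why: Grignard 1,2-addition to a non-enolisable aldehyde; the new carbinol centre is racemic on purpose because step 3 destroys it.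

Step 3
Reactants: 3 rac-1-[4-(benzyloxy)-3,5-dimethoxyphenyl]prop-2-en-1-ol; 4 triethyl orthoacetate
Product: 6 ethyl (4E)-5-[4-(benzyloxy)-3,5-dimethoxyphenyl]pent-4-enoate, via allyl ketene acetal 5 (not isolated)
Conditions: MeC(OEt)3 (5 equiv), EtCO2H (cat.), 140 °C, EtOH distilled off
Reagents that add atoms: none
Why: Johnson–Claisen rearrangement: acid-catalysed exchange and loss of ethanol give 5, whose chair [3,3] shift with the aryl group equatorial should give the E-alkene conjugated with the arene and the two-carbon ester arm.

Step 4
Reactants: 6 ethyl (4E)-5-[4-(benzyloxy)-3,5-dimethoxyphenyl]pent-4-enoate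
Product: 7 ethyl 3-{(2S,3S)-3-[4-(benzyloxy)-3,5-dimethoxyphenyl]oxiran-2-yl}propanoate
Conditions: L-fructose-derived Shi ketone (0.3 equiv), KHSO5 (as 2KHSO5·KHSO4·K2SO4), K2CO3, Bu4NHSO4 (cat.), MeCN/CH2(OMe)2/aq Na2B4O7 buffer, 0 °C
Reagents that add atoms: potassium peroxymonosulfate, [K+].[O-]S(=O)(=O)OO
Why: Shi asymmetric epoxidation of an E-disubstituted styrene-type alkene through the spiro transition state of the chiral dioxirane; the D-fructose-derived ketone gives (R,R) epoxides from such alkenes, so its enantiomer should give the (S,S) epoxide, which fixes C3 directly and C2 after inversion; the ester tolerates the buffered medium.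

Step 5
Reactants: 7 ethyl 3-{(2S,3S)-3-[4-(benzyloxy)-3,5-dimethoxyphenyl]oxiran-2-yl}propanoate
Product: 9 (5S,6R)-6-[4-(benzyloxy)-3,5-dimethoxyphenyl]-5-hydroxyoxan-2-one, via epoxy acid 8 (not isolated)
Conditions: LiOH, THF/H2O, 0 °C → rt; H3PO4 to pH 4, 0 °C, extract (CH2Cl2); CSA (5 mol %), CH2Cl2, 0 °C
Reagents that add atoms: lithium hydroxide, [Li+].[OH-]
Why: Saponification, then acid-catalysed intramolecular epoxide opening by the carboxyl group: 6-endo attack at the benzylic carbon, whose C–O bond is the more polarised one, with inversion should give the trans lactone, while the epoxide oxygen stays on C5 with retention; using the free acid avoids an orthoester-type intermediate that could collapse to an open hydroxy ester.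

Step 6
Reactants: 9 (5S,6R)-6-[4-(benzyloxy)-3,5-dimethoxyphenyl]-5-hydroxyoxan-2-one
Product: 10 (5S,6R)-5-(benzyloxy)-6-[4-(benzyloxy)-3,5-dimethoxyphenyl]oxan-2-one
Conditions: BnBr, Ag2O, Bu4NI (cat.), 4 Å sieves, CH2Cl2, rt, dark
Reagents that add atoms: benzyl bromide, BrCc1ccccc1
Why: Silver-assisted Williamson benzylation under neutral conditions, with no free alkoxide (which would move the acyl group to the five-membered lactone) and no strong acid (which could ionise the benzylic lactone C–O bond); benzyl is chosen because it cannot migrate to the neighbouring alkoxide released in step 10 and is removed in step 13.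

Step 7
Reactants: 11 3-(3-hydroxyphenyl)propanoic acid
Product: 12 benzyl 3-[3-(benzyloxy)phenyl]propanoate
Conditions: BnBr (2.3 equiv), K2CO3, DMF, 60 °C
Reagents that add atoms: benzyl bromide, BrCc1ccccc1
Why: Double O-alkylation of carboxylate and phenoxide in one operation (Williamson etherification and carboxylate alkylation).

Step 8
Reactants: 12 benzyl 3-[3-(benzyloxy)phenyl]propanoate
Product: 13 3-[3-(benzyloxy)phenyl]propanal
Conditions: iBu2AlH (1.05 equiv), CH2Cl2, −78 °C; MeOH, aq KNaC4H4O6
Reagents that add atoms: none
Why: Partial ester reduction with iBu2AlH at −78 °C through a tetrahedral aluminium hemiacetal that holds until work-up; the aryl benzyl ether is inert.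

Step 9
Reactants: 13 3-[3-(benzyloxy)phenyl]propanal; 14 1-(triphenylphosphoranylidene)propan-2-one
Product: 15 (3E)-6-[3-(benzyloxy)phenyl]hex-3-en-2-one
Conditions: PhMe, 80 °C
Reagents that add atoms: none
Why: Wittig olefination with a stabilised acyl ylide, which should be E-selective because oxaphosphetane formation is reversible.

Step 10
Reactants: 10 (5S,6R)-5-(benzyloxy)-6-[4-(benzyloxy)-3,5-dimethoxyphenyl]oxan-2-one; 15 (3E)-6-[3-(benzyloxy)phenyl]hex-3-en-2-one
Product: 19 (2R,3S)-3-(benzyloxy)-2-[4-(benzyloxy)-3,5-dimethoxyphenyl]-5-{2-[3-(benzyloxy)phenyl]ethyl}-2,3,4,4a,5,6-hexahydro-7H-chromen-7-one (mixture at C4a and C5), via silyl ketene acetal 16 (not isolated), via keto lactone silyl enol ether 17 (not isolated), via hydroxy diketone 18 (not isolated)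
Conditions: LiN(iPr)2, Me3SiCl, THF, −78 °C; evaporate, pentane, filter; 15, Me3SiOTf (10 mol %), CH2Cl2, −78 °C; evaporate; KOtBu (2.5 equiv), tBuOH, THF, 0 °C → rt; AcOH; TsOH·H2O (10 mol %), MgSO4, PhMe, 40 °C
Reagents that add atoms: none
Why: Proposed new method: LiN(iPr)2 with Me3SiCl present converts 10 into the silyl ketene acetal 16, a neutral, soft enolate equivalent that cannot self-condense. Catalytic Me3SiOTf silylates the carbonyl oxygen of 15, and C4a of 16 attacks the β-carbon of the resulting silyloxyallyl cation (Mukaiyama–Michael, bond C4a–C5) to give the silyl enol ether 17; attack of a silyl ketene acetal at the soft β-terminus of an O-silylated enone is what secures 1,4- over 1,2-addition. KOtBu cleaves the silyl enol ether and, with tBuOH as proton shuttle, equilibrates the ketone enolates; only the methyl-side (C8) enolate can reach the lactone carbonyl C8a through a six-membered transition state (6-exo-trig Claisen closure of ring A, bond C8–C8a), whereas the C6 enolate could only form a cyclobutanone. Collapse of the tetrahedral intermediate expels O1 as the C2 alkoxide, and irreversible deprotonation of the 1,3-diketone 18 pulls the reversible side equilibria (retro-Michael, enol lactone formation) forward. After neutralisation, TsOH adds the C2 hydroxyl to the C8a carbonyl (6-exo-trig hemiketal formation; reaching C7 would need an eight-membered ring) and dehydration recloses ring C as the vinylogous ester 19. The closest known reaction types are the Michael–Claisen annulation of ester enolates with enones to cyclohexane-1,3-diones, Mukaiyama–Michael addition of lactone silyl ketene acetals, C-acylation of ketone enolates by lactones and acid-catalysed enol etherification of 1,3-diones; new is their combination on a lactone whose ring oxygen is expelled and then returned as the enol ether oxygen. No lasting stereocentre is formed: C4a and C5 arise as a mixture and become sp2 in step 11, while C2 and C3 are not enolisable at any stage. The benzyloxy group on C3 is γ to the lactone carbonyl, so no enolate can expel it, and as an ether it cannot migrate to the adjacent C2 alkoxide, so O1 is the only oxygen able to close onto C8a.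

Step 11
Reactants: 19 (2R,3S)-3-(benzyloxy)-2-[4-(benzyloxy)-3,5-dimethoxyphenyl]-5-{2-[3-(benzyloxy)phenyl]ethyl}-2,3,4,4a,5,6-hexahydro-7H-chromen-7-one
Product: 22 (2R,3S)-3-(benzyloxy)-2-[4-(benzyloxy)-3,5-dimethoxyphenyl]-5-{2-[3-(benzyloxy)phenyl]ethyl}-3,4-dihydro-2H-chromen-7-ol, via silyl dienol ether 20 (not isolated), via cross-conjugated dienone 21 (not isolated)
Conditions: LiN(iPr)2, THF, −78 °C; Me3SiCl; then Pd(OAc)2 (1.1 equiv), MeCN, rt
Reagents that add atoms: none
Why: Saegusa–Ito dehydrogenation: kinetic deprotonation of the vinylogous ester at C6 (the α′ site) and O-silylation give 20; Pd(OAc)2 (divalent palladium) forms the C6 palladium enolate and β-hydride elimination of H5 gives 21, which tautomerises (H4a to O7) to the phenol and erases C4a and C5; C2, C3 and the benzyl ethers are not involved.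

Step 12
Reactants: 22 (2R,3S)-3-(benzyloxy)-2-[4-(benzyloxy)-3,5-dimethoxyphenyl]-5-{2-[3-(benzyloxy)phenyl]ethyl}-3,4-dihydro-2H-chromen-7-ol
Product: 23 (2R,3S)-3-(benzyloxy)-2-[4-(benzyloxy)-3,5-dimethoxyphenyl]-5-{2-[3-(benzyloxy)phenyl]ethyl}-7-methoxy-3,4-dihydro-2H-chromene
Conditions: MeI, K2CO3, acetone, 50 °C
Reagents that add atoms: methyl iodide, CI
Why: Williamson methylation of the only free hydroxyl, the C7 phenol; O3 and the other two phenols are benzyl ethers, so the position of the methyl ether is unambiguous.

Step 13
Reactants: 23 (2R,3S)-3-(benzyloxy)-2-[4-(benzyloxy)-3,5-dimethoxyphenyl]-5-{2-[3-(benzyloxy)phenyl]ethyl}-7-methoxy-3,4-dihydro-2H-chromene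
Product: 24 (2R,3S)-2-(4-hydroxy-3,5-dimethoxyphenyl)-5-[2-(3-hydroxyphenyl)ethyl]-7-methoxy-3,4-dihydro-2H-chromen-3-ol
Conditions: H2 (1 atm), Pd(OH)2/C, EtOAc/MeOH, rt
Reagents that add atoms: none
Why: Catalytic hydrogenolysis of two aryl benzyl ethers and the secondary benzyl ether on O3; under neutral conditions at 1 atm the cyclic C2–O1 benzylic ether of a flavan should survive, and C2 and C3 are untouched.

## Compound list

1 | syringaldehyde (4-hydroxy-3,5-dimethoxybenzaldehyde) | COc1cc(C=O)cc(OC)c1O | starting material
2 | 4-(benzyloxy)-3,5-dimethoxybenzaldehyde | COc1cc(C=O)cc(OC)c1OCc1ccccc1 | intermediate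
3 | rac-1-[4-(benzyloxy)-3,5-dimethoxyphenyl]prop-2-en-1-ol | C=CC(O)c1cc(OC)c(OCc2ccccc2)c(OC)c1 | intermediate
4 | triethyl orthoacetate | CCOC(C)(OCC)OCC | starting material
5 | 2-(benzyloxy)-5-{1-[(1-ethoxyethenyl)oxy]prop-2-en-1-yl}-1,3-dimethoxybenzene (allyl ketene acetal, racemic) | C=CC(OC(=C)OCC)c1cc(OC)c(OCc2ccccc2)c(OC)c1 | intermediate
6 | ethyl (4E)-5-[4-(benzyloxy)-3,5-dimethoxyphenyl]pent-4-enoate | CCOC(=O)CC/C=C/c1cc(OC)c(OCc2ccccc2)c(OC)c1 | intermediate
7 | ethyl 3-{(2S,3S)-3-[4-(benzyloxy)-3,5-dimethoxyphenyl]oxiran-2-yl}propanoate | CCOC(=O)CC[C@@H]1O[C@H]1c1cc(OC)c(OCc2ccccc2)c(OC)c1 | intermediate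
8 | 3-{(2S,3S)-3-[4-(benzyloxy)-3,5-dimethoxyphenyl]oxiran-2-yl}propanoic acid | OC(=O)CC[C@@H]1O[C@H]1c1cc(OC)c(OCc2ccccc2)c(OC)c1 | intermediate
9 | (5S,6R)-6-[4-(benzyloxy)-3,5-dimethoxyphenyl]-5-hydroxyoxan-2-one | O=C1CC[C@H](O)[C@@H](c2cc(OC)c(OCc3ccccc3)c(OC)c2)O1 | intermediate
10 | (5S,6R)-5-(benzyloxy)-6-[4-(benzyloxy)-3,5-dimethoxyphenyl]oxan-2-one | O=C1CC[C@H](OCc2ccccc2)[C@@H](c2cc(OC)c(OCc3ccccc3)c(OC)c2)O1 | intermediate
11 | 3-(3-hydroxyphenyl)propanoic acid | OC(=O)CCc1cccc(O)c1 | starting material
12 | benzyl 3-[3-(benzyloxy)phenyl]propanoate | O=C(CCc1cccc(OCc2ccccc2)c1)OCc1ccccc1 | intermediate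
13 | 3-[3-(benzyloxy)phenyl]propanal | O=CCCc1cccc(OCc2ccccc2)c1 | intermediate
14 | 1-(triphenylphosphoranylidene)propan-2-one | CC(=O)C=P(c1ccccc1)(c1ccccc1)c1ccccc1 | starting material
15 | (3E)-6-[3-(benzyloxy)phenyl]hex-3-en-2-one | CC(=O)/C=C/CCc1cccc(OCc2ccccc2)c1 | intermediate
16 | (2R,3S)-3-(benzyloxy)-2-[4-(benzyloxy)-3,5-dimethoxyphenyl]-6-[(trimethylsilyl)oxy]-3,4-dihydro-2H-pyran | C[Si](C)(C)OC1=CC[C@H](OCc2ccccc2)[C@@H](c2cc(OC)c(OCc3ccccc3)c(OC)c2)O1 | intermediate
17 | (5S,6R)-5-(benzyloxy)-6-[4-(benzyloxy)-3,5-dimethoxyphenyl]-3-{1-[3-(benzyloxy)phenyl]-5-[(trimethylsilyl)oxy]hex-4-en-3-yl}oxan-2-one (mixture at C3 and the side-chain carbon) | CC(O[Si](C)(C)C)=CC(CCc1cccc(OCc2ccccc2)c1)C1C[C@H](OCc2ccccc2)[C@@H](c2cc(OC)c(OCc3ccccc3)c(OC)c2)OC1=O | intermediate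
18 | 4-{(2S,3R)-2-(benzyloxy)-3-[4-(benzyloxy)-3,5-dimethoxyphenyl]-3-hydroxypropyl}-5-{2-[3-(benzyloxy)phenyl]ethyl}cyclohexane-1,3-dione (mixture at C4 and C5) | O=C1CC(=O)C(C[C@H](OCc2ccccc2)[C@H](O)c2cc(OC)c(OCc3ccccc3)c(OC)c2)C(CCc2cccc(OCc3ccccc3)c2)C1 | intermediate
19 | (2R,3S)-3-(benzyloxy)-2-[4-(benzyloxy)-3,5-dimethoxyphenyl]-5-{2-[3-(benzyloxy)phenyl]ethyl}-2,3,4,4a,5,6-hexahydro-7H-chromen-7-one (mixture at C4a and C5) | O=C1CC(CCc2cccc(OCc3ccccc3)c2)C2C[C@H](OCc3ccccc3)[C@@H](c3cc(OC)c(OCc4ccccc4)c(OC)c3)OC2=C1 | intermediate
20 | (2R,3S)-3-(benzyloxy)-2-[4-(benzyloxy)-3,5-dimethoxyphenyl]-5-{2-[3-(benzyloxy)phenyl]ethyl}-7-[(trimethylsilyl)oxy]-3,4,4a,5-tetrahydro-2H-chromene (mixture at C4a and C5) | C[Si](C)(C)OC1=CC(CCc2cccc(OCc3ccccc3)c2)C2C[C@H](OCc3ccccc3)[C@@H](c3cc(OC)c(OCc4ccccc4)c(OC)c3)OC2=C1 | intermediate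
21 | (2R,3S)-3-(benzyloxy)-2-[4-(benzyloxy)-3,5-dimethoxyphenyl]-5-{2-[3-(benzyloxy)phenyl]ethyl}-2,3,4,4a-tetrahydro-7H-chromen-7-one (mixture at C4a) | O=C1C=C(CCc2cccc(OCc3ccccc3)c2)C2C[C@H](OCc3ccccc3)[C@@H](c3cc(OC)c(OCc4ccccc4)c(OC)c3)OC2=C1 | intermediate
22 | (2R,3S)-3-(benzyloxy)-2-[4-(benzyloxy)-3,5-dimethoxyphenyl]-5-{2-[3-(benzyloxy)phenyl]ethyl}-3,4-dihydro-2H-chromen-7-ol | Oc1cc(CCc2cccc(OCc3ccccc3)c2)c2c(c1)O[C@H](c1cc(OC)c(OCc3ccccc3)c(OC)c1)[C@@H](OCc1ccccc1)C2 | intermediate
23 | (2R,3S)-3-(benzyloxy)-2-[4-(benzyloxy)-3,5-dimethoxyphenyl]-5-{2-[3-(benzyloxy)phenyl]ethyl}-7-methoxy-3,4-dihydro-2H-chromene | COc1cc(CCc2cccc(OCc3ccccc3)c2)c2c(c1)O[C@H](c1cc(OC)c(OCc3ccccc3)c(OC)c1)[C@@H](OCc1ccccc1)C2 | intermediate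
24 | (2R,3S)-2-(4-hydroxy-3,5-dimethoxyphenyl)-5-[2-(3-hydroxyphenyl)ethyl]-7-methoxy-3,4-dihydro-2H-chromen-3-ol | COc1cc(CCc2cccc(O)c2)c2c(c1)O[C@H](c1cc(OC)c(O)c(OC)c1)[C@@H](O)C2 | target

## Step count and least certain steps

Total: 13 steps. Longest linear sequence: 10 steps (steps 1 to 6 and 10 to 13, from 1 to 24). The enone branch (steps 7 to 9) is three steps.

Step 10 (key step, the one labelled as a proposed new method).
- What may go wrong: ionisation of the benzylic C–O bond of 16 or 17 by the silyl triflate, with loss of configuration at C2. In the base stage, retro-Michael cleavage or intermolecular aldol condensation of the methyl ketone could outrun the Claisen closure. In the acid stage, the C2–O1 bond could ionise again.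
- Fallback with known chemistry only, from 10 back to 19: the lactone is replaced by an open-chain ester so that the annulation is the classical ester enolate case. 10 is opened with LiOH (THF/H2O) and the lithium carboxylate is methylated with MeI in DMF to methyl (4S,5R)-4-(benzyloxy)-5-[4-(benzyloxy)-3,5-dimethoxyphenyl]-5-hydroxypentanoate F1. This is silylated at once (Et3SiOTf, 2,6-lutidine) to methyl (4S,5R)-4-(benzyloxy)-5-[4-(benzyloxy)-3,5-dimethoxyphenyl]-5-[(triethylsilyl)oxy]pentanoate F2. The lithium enolate of F2 (LiN(iPr)2, THF, −78 °C) is added to 15 and left to equilibrate to the 1,4-adduct. KOtBu then closes ring A by ester Claisen condensation with loss of methoxide, giving the cyclohexane-1,3-dione F3. TsOH in moist CH2Cl2 removes the silyl group and closes O1 onto C8a to return 19.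

Step 5.
- What may go wrong: attack of the carboxyl group at the non-benzylic epoxide carbon (5-exo mode), partial SN1 character at the benzylic carbon with erosion of the trans relationship, and acyl migration of the free hydroxy lactone 9 to the five-membered lactone before step 6 caps the hydroxyl.
- Fallback, from 6 back to 10: the exo mode is made the intended one in the enantiomeric series, and the six-membered lactone is closed by acyl transfer with retention. 6 is epoxidised with the D-fructose-derived ketone to ethyl 3-{(2R,3R)-3-[4-(benzyloxy)-3,5-dimethoxyphenyl]oxiran-2-yl}propanoate F4. Saponification (LiOH) and warming of the carboxylate open the epoxide at the non-benzylic carbon with clean inversion and give (5S)-5-{(R)-[4-(benzyloxy)-3,5-dimethoxyphenyl](hydroxy)methyl}oxolan-2-one F5, which already has the required anti configuration. Silylation (tBuMe2SiCl, imidazole) gives the silyl ether F6. MeNH(OMe)·HCl with AlMe3 opens it to the hydroxy Weinreb amide F7. Benzylation (BnBr, Ag2O) gives the benzyl ether F8. HF·pyridine, then CSA in PhMe, removes the silyl group and lactonises through the benzylic oxygen to 10.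

Step 11.
- What may go wrong: deprotonation at C4a instead of C6, incomplete silylation, or slow palladium-mediated dehydrogenation that leaves 19, and oxidation at the activated C4 position once ring A is aromatic.
- Fallback, from 19 directly to 23, skipping 22: iodine in methanol at reflux, an oxidative aromatisation in which α-iodination, loss of HI and ketalisation–elimination at C7 aromatise ring A and install the C7 methyl ether in one operation. The HI formed must be watched for exchange at the enol ether and solvolysis at C2. No new compound is needed.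

Step 13.
- What may go wrong: reductive cleavage of the C2–O1 benzylic bond in competition with the slowest debenzylation (the secondary ether on O3), or stalling at a partly debenzylated stage.
- Fallback, from 23 to 24: Lewis acid dealkylation instead of reduction, with BCl3 and pentamethylbenzene as cation scavenger in CH2Cl2 at −78 °C, which should spare the aryl methyl ethers at that temperature. No new compound is needed.

## Further compounds

F1 | step 10 | methyl (4S,5R)-4-(benzyloxy)-5-[4-(benzyloxy)-3,5-dimethoxyphenyl]-5-hydroxypentanoate | COC(=O)CC[C@H](OCc1ccccc1)[C@H](O)c1cc(OC)c(OCc2ccccc2)c(OC)c1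
F2 | step 10 | methyl (4S,5R)-4-(benzyloxy)-5-[4-(benzyloxy)-3,5-dimethoxyphenyl]-5-[(triethylsilyl)oxy]pentanoate | COC(=O)CC[C@H](OCc1ccccc1)[C@H](O[Si](CC)(CC)CC)c1cc(OC)c(OCc2ccccc2)c(OC)c1
F3 | step 10 | 4-{(2S,3R)-2-(benzyloxy)-3-[4-(benzyloxy)-3,5-dimethoxyphenyl]-3-[(triethylsilyl)oxy]propyl}-5-{2-[3-(benzyloxy)phenyl]ethyl}cyclohexane-1,3-dione (mixture at C4 and C5) | O=C1CC(=O)C(C[C@H](OCc2ccccc2)[C@H](O[Si](CC)(CC)CC)c2cc(OC)c(OCc3ccccc3)c(OC)c2)C(CCc2cccc(OCc3ccccc3)c2)C1
F4 | step 5 | ethyl 3-{(2R,3R)-3-[4-(benzyloxy)-3,5-dimethoxyphenyl]oxiran-2-yl}propanoate | CCOC(=O)CC[C@H]1O[C@@H]1c1cc(OC)c(OCc2ccccc2)c(OC)c1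
F5 | step 5 | (5S)-5-{(R)-[4-(benzyloxy)-3,5-dimethoxyphenyl](hydroxy)methyl}oxolan-2-one | O=C1CC[C@H](O1)[C@H](O)c1cc(OC)c(OCc2ccccc2)c(OC)c1
F6 | step 5 | (5S)-5-{(R)-[4-(benzyloxy)-3,5-dimethoxyphenyl][(tert-butyldimethylsilyl)oxy]methyl}oxolan-2-one | O=C1CC[C@H](O1)[C@H](O[Si](C)(C)C(C)(C)C)c1cc(OC)c(OCc2ccccc2)c(OC)c1
F7 | step 5 | (4S,5R)-5-[4-(benzyloxy)-3,5-dimethoxyphenyl]-5-[(tert-butyldimethylsilyl)oxy]-4-hydroxy-N-methoxy-N-methylpentanamide | CON(C)C(=O)CC[C@H](O)[C@H](O[Si](C)(C)C(C)(C)C)c1cc(OC)c(OCc2ccccc2)c(OC)c1
F8 | step 5 | (4S,5R)-4-(benzyloxy)-5-[4-(benzyloxy)-3,5-dimethoxyphenyl]-5-[(tert-butyldimethylsilyl)oxy]-N-methoxy-N-methylpentanamide | CON(C)C(=O)CC[C@H](OCc1ccccc1)[C@H](O[Si](C)(C)C(C)(C)C)c1cc(OC)c(OCc2ccccc2)c(OC)c1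
F0 | step 11 | none | none
F0 | step 13 | none | none
A1 | alternative 1 | 4-[(2S,3S)-5-{2-[3-(benzyloxy)phenyl]ethyl}-7-methoxy-3-(4,4,5,5-tetramethyl-1,3,2-dioxaborolan-2-yl)-3,4-dihydro-2H-chromen-2-yl]-2,6-dimethoxyphenol (2,3-trans, spatial arrangement of 24) | COc1cc(CCc2cccc(OCc3ccccc3)c2)c2c(c1)O[C@H](c1cc(OC)c(O)c(OC)c1)[C@@H](B1OC(C)(C)C(C)(C)O1)C2
A2 | alternative 1 | 3-{2-[3-(benzyloxy)phenyl]ethyl}-2-(hydroxymethyl)-5-methoxyphenol | COc1cc(O)c(CO)c(CCc2cccc(OCc3ccccc3)c2)c1
A3 | alternative 1 | 2,6-dimethoxy-4-[(E)-2-(4,4,5,5-tetramethyl-1,3,2-dioxaborolan-2-yl)ethenyl]phenol | COc1cc(/C=C/B2OC(C)(C)C(C)(C)O2)cc(OC)c1O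
A4 | alternative 2 | 4-[(2R,3S)-5-{2-[3-(benzyloxy)phenyl]ethyl}-3-hydroxy-7-methoxy-3,4-dihydro-2H-chromen-2-yl]-2,6-dimethoxyphenyl 4-methylbenzenesulfonate | COc1cc(CCc2cccc(OCc3ccccc3)c2)c2c(c1)O[C@H](c1cc(OC)c(OS(=O)(=O)c3ccc(C)cc3)c(OC)c1)[C@@H](O)C2
A5 | alternative 2 | 4-{(R)-(3-{2-[3-(benzyloxy)phenyl]ethyl}-5-methoxyphenoxy)[(2S)-oxiran-2-yl]methyl}-2,6-dimethoxyphenyl 4-methylbenzenesulfonate | COc1cc(CCc2cccc(OCc3ccccc3)c2)cc(c1)O[C@H](c1cc(OC)c(OS(=O)(=O)c3ccc(C)cc3)c(OC)c1)[C@@H]1CO1
A6 | alternative 3 | (2R,3S)-2-[4-(benzyloxy)-3,5-dimethoxyphenyl]-5-{2-[3-(benzyloxy)phenyl]ethyl}-7-methoxy-3-(methoxymethoxy)-3,4-dihydro-2H-chromene | COc1cc(CCc2cccc(OCc3ccccc3)c2)c2c(c1)O[C@H](c1cc(OC)c(OCc3ccccc3)c(OC)c1)[C@@H](OCOC)C2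
A7 | alternative 3 | (1R,2S)-1-[4-(benzyloxy)-3,5-dimethoxyphenyl]-3-(2-{2-[3-(benzyloxy)phenyl]ethyl}-6-bromo-4-methoxyphenyl)-2-(methoxymethoxy)propan-1-ol | COc1cc(Br)c(C[C@H](OCOC)[C@H](O)c2cc(OC)c(OCc3ccccc3)c(OC)c2)c(CCc2cccc(OCc3ccccc3)c2)c1
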